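**Plan**
- Retrosynthetic cuts, in order: C11–O (Mitsunobu to umbelliferone), C9–C11 (methylenation and hydroboration of a C9 ketone), C3–C4 (ring A), C6–O (γ-oxidation of an enone), then C10–C1 and C10–CH3 (two enolate alkylations). This leads back to (R)-carvone.
- Forward: the carvone ring is ring B throughout. Its C=O is C9, its C(CH3)=CH is C8=C7, its allylic CH2 is C6, its stereocentre is C5 and its α′-carbon is C10. C10 is made quaternary, C6 is oxygenated, ring A is then closed, and C11 and the coumarin are added last.
- Enabling feature: C4 is a gem-dimethyl carbon bonded to ring-B carbon C5, which is the hydrogen-atom adduct of carvone's isopropenyl group. C3 is a carbonyl carbon reached from C10 through C1–C2, so a tertiary C4 radical closes the six-membered ring A (C3, C4, C5, C10, C1, C2) onto a C3 aldehyde.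
- Stereochemistry: C5 comes from (R)-carvone; C10 from allylation anti to the isopropenyl group; C6 from oxidant approach anti to the same group; the trans ring fusion follows from C5 and C10; C9 from hydroboration on the α face; the C3 carbinol centre is erased by the final oxidation.

Key step: step 6

Remark: ring positions C1–C12 in the text follow the drimane numbering of the target, while systematic names use their own locants. Compounds 11–16 are carried as C3-epimer mixtures and C3 is written without configuration.

Step 1
Reactants: 1 (R)-(−)-carvone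
Product: 3 6-methylcarvone (C6 epimers), via lithium enolate 2 (not isolated)
Conditions: LiN(i-Pr)2 (LDA), THF, −78 °C; then MeI, −78 → 0 °C
Reagents that add atoms: iodomethane, SMILES CI
Why: Kinetic deprotonation of the enone at the α′-CH2 (C10) gives the cross-conjugated lithium enolate, whose C-methylation (enolate alkylation) should occur mainly anti to the isopropenyl group; the new centre is re-enolised in step 2, so its configuration does not matter.

Step 2
Reactants: 3 6-methylcarvone (C6 epimers)
Product: 5 (5S,6S)-6-allyl-2,6-dimethyl-5-(prop-1-en-2-yl)cyclohex-2-en-1-one, via lithium enolate 4 (not isolated)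
Conditions: LDA, THF/DMPU, −78 °C; then allyl bromide, −78 °C → rt
Reagents that add atoms: allyl bromide, SMILES C=CCBr
Why: Enolate alkylation of the tetrasubstituted cross-conjugated enolate with the reactive allylic bromide should occur on the face anti to the adjacent isopropenyl group (1,2-induction from C5), making C10 quaternary with CH3 cis and the three-carbon arm trans to the isopropenyl group, the relationship that later enforces the trans ring fusion.

Step 3
Reactants: 5 (5S,6S)-6-allyl-2,6-dimethyl-5-(prop-1-en-2-yl)cyclohex-2-en-1-one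
Product: 8 (4S,5S,6S)-6-allyl-4-hydroxy-2,6-dimethyl-5-(prop-1-en-2-yl)cyclohex-2-en-1-one, via lithium dienolate 6 (not isolated), via silyl dienol ether 7 (not isolated)
Conditions: LDA, THF/DMPU, −78 °C; TMSCl; then m-CPBA, NaHCO3, CH2Cl2, −40 °C; aq. citric acid work-up
Reagents that add atoms: m-chloroperbenzoic acid, SMILES OOC(=O)c1cccc(Cl)c1
Why: Because the α′-position is now quaternary, LDA can only remove a γ-proton at C6 to give the linear dienolate, and peracid oxidation of its 1-silyloxy-1,3-diene at the distal C6=C7 bond (vinylogous Rubottom oxidation, the reaction type used for 6-hydroxylation of steroidal dienol ethers) should deliver oxygen to C6 anti to the neighbouring isopropenyl group and the pseudoaxial C10 methyl, giving the trans γ-hydroxy enone.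

Step 4
Reactants: 8 (4S,5S,6S)-6-allyl-4-hydroxy-2,6-dimethyl-5-(prop-1-en-2-yl)cyclohex-2-en-1-one
Product: 9 (1S,5S,6S)-5-allyl-3,5-dimethyl-4-oxo-6-(prop-1-en-2-yl)cyclohex-2-en-1-yl acetate
Conditions: Ac2O, pyridine, DMAP (cat.), CH2Cl2, 0 °C
Reagents that add atoms: acetic anhydride, SMILES CC(=O)OC(C)=O
Why: DMAP-catalysed acylation of the only hydroxyl group installs the C6 acetate of the target at the one stage where no other alcohol is present, so no protecting group is needed later.

Step 5
Reactants: 9 (1S,5S,6S)-5-allyl-3,5-dimethyl-4-oxo-6-(prop-1-en-2-yl)cyclohex-2-en-1-yl acetate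
Product: 10 (1S,5S,6S)-3,5-dimethyl-4-oxo-5-(3-oxopropyl)-6-(prop-1-en-2-yl)cyclohex-2-en-1-yl acetate
Conditions: PdCl2(PhCN)2 (cat.), CuCl2·2H2O (cat.), AgNO2 (cat.), O2 (1 atm), t-BuOH/MeNO2, 25 °C
Reagents that add atoms: dioxygen, SMILES O=O
Why: Nitrite-modified Wacker oxidation is aldehyde-selective (anti-Markovnikov) for unbiased monosubstituted alkenes, while the 1,1-disubstituted isopropenyl group and the electron-poor trisubstituted enone alkene are poor substrates for divalent palladium, so only the allyl group should be oxidised, to the C3 aldehyde.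

Step 6
Reactants: 10 (1S,5S,6S)-3,5-dimethyl-4-oxo-5-(3-oxopropyl)-6-(prop-1-en-2-yl)cyclohex-2-en-1-yl acetate
Product: 11 6α-acetoxy-3-hydroxy-11-nordrim-7-en-9-one (5α-H; 10β-CH3; C3 epimers)
Conditions: Fe(acac)3 (30 mol %), PhSiH3, EtOH/ethylene glycol, 0.02 M, 50 °C, argon
Reagents that add atoms: none
Why: Fe(acac)3 and PhSiH3 in EtOH generate an iron hydride that transfers a hydrogen atom to the terminal CH2 of the electron-rich 1,1-disubstituted isopropenyl group, giving the tertiary C4 radical, which adds to the tethered aldehyde carbon C3; the C3 alkoxy radical is then reduced by divalent iron and protonated by EtOH, which returns the trivalent iron alkoxide to the cycle. The closest known reaction type is the Mukaiyama-type, HAT-initiated reductive cyclisation of alkene-tethered carbonyl compounds, itself related to classical 6-exo radical cyclisations onto aldehydes. Ring A closes in the 6-exo-trig mode onto the C=O group, and the hydrogen atom delivered to CH2 completes the gem-dimethyl group, so C4 becomes quaternary but not stereogenic. The trans ring fusion is inherited and not made here: C4 (on C5) and C1 (on C10) are trans and both equatorial in the reactive chair, so only the trans-decalin can form, while the new carbinol centre C3 is uncontrolled and is erased in step 10. The step needs chemoselective hydrogen-atom transfer to the isopropenyl group over the enone C7=C8 bond, and cyclisation faster than reduction of the radical or reversal by β-scission; the first should be secured by the electron-poor, trisubstituted nature of the enone alkene, the second by high dilution, the gauche arrangement of the two equatorial arms and rapid quenching of the alkoxy radical in the protic medium.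

Step 7
Reactants: 11 6α-acetoxy-3-hydroxy-11-nordrim-7-en-9-one (C3 epimers)
Product: 12 6α-acetoxydrima-7,9(11)-dien-3-ol (C3 epimers)
Conditions: Zn, CH2Br2, TiCl4 (pre-formed reagent), THF/CH2Cl2, 0 °C → rt; NaHCO3 quench
Reagents that add atoms: dibromomethane, SMILES BrCBr
Why: The non-basic titanium methylene reagent from Zn, CH2Br2 and TiCl4 (Takai–Lombardo methylenation) olefinates hindered and conjugated ketones but not esters and tolerates free hydroxyl groups, so the C9 carbonyl should give the 7,9(11)-diene without touching the acetate.

Step 8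
Reactants: 12 6α-acetoxydrima-7,9(11)-dien-3-ol (C3 epimers)
Product: 14 6α-acetoxydrim-7-ene-3,11-diol (9α-H; C3 epimers), via bis(9-BBN) adduct 13 (not isolated)
Conditions: 9-BBN, THF, 0 → 45 °C; then 30% H2O2, aq. NaOAc, 0 °C → rt
Reagents that add atoms: hydrogen peroxide, SMILES OO
Why: Hydroboration–oxidation with bulky 9-BBN should place boron on the unhindered terminal carbon C11 of the exocyclic alkene and hydrogen on C9 from the α face, anti to the axial C10 methyl, which sets the C9 stereocentre (9α-H, equatorial CH2OH) and leaves the trisubstituted C7=C8 bond and the acetate untouched, buffered peroxide then giving the primary alcohol.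

Step 9
Reactants: 14 6α-acetoxydrim-7-ene-3,11-diol (C3 epimers); 15 umbelliferone (7-hydroxy-2H-chromen-2-one)
Product: 16 7-[(6α-acetoxy-3-hydroxydrim-7-en-11-yl)oxy]-2H-chromen-2-one (C3 epimers)
Conditions: PPh3, DIAD, THF, 0 °C → rt
Reagents that add atoms: none
Why: Mitsunobu etherification should activate only the primary C11 alcohol (the secondary C3 alcohol next to quaternary C4 is inert), and the acidic phenol of umbelliferone displaces the oxyphosphonium group by SN2 at CH2, no stereocentre being involved.

Step 10
Reactants: 16 7-[(6α-acetoxy-3-hydroxydrim-7-en-11-yl)oxy]-2H-chromen-2-one (C3 epimers)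
Product: 17 7-[(6α-acetoxy-3-oxodrim-7-en-11-yl)oxy]-2H-chromen-2-one (CNP0140705.1)
Conditions: Dess–Martin periodinane, NaHCO3, CH2Cl2, 0 °C → rt
Reagents that add atoms: none
Why: Dess–Martin oxidation of the single remaining secondary alcohol should converge both C3 epimers on the ketone under buffered conditions that leave the allylic acetate, the alkene and the coumarin untouched.

**Compound list**
1 | (R)-(−)-carvone, (5R)-2-methyl-5-(prop-1-en-2-yl)cyclohex-2-en-1-one | CC1=CC[C@H](CC1=O)C(C)=C | starting material
2 | lithium enolate of 1 (cross-conjugated, formed at the α′-carbon) | C1C=C(C)C(O[Li])=C[C@@H]1C(C)=C | intermediate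
3 | 6-methylcarvone, (5R)-2,6-dimethyl-5-(prop-1-en-2-yl)cyclohex-2-en-1-one, C6 epimers | CC1=CC[C@H](C(C)C1=O)C(C)=C | intermediate
4 | lithium enolate of 3 (tetrasubstituted, cross-conjugated) | C1C=C(C)C(O[Li])=C(C)[C@@H]1C(C)=C | intermediate
5 | (5S,6S)-6-allyl-2,6-dimethyl-5-(prop-1-en-2-yl)cyclohex-2-en-1-one (allyl trans, methyl cis to isopropenyl) | C1C=C(C)C(=O)[C@@](C)(CC=C)[C@@H]1C(C)=C | intermediate
6 | lithium dienolate of 5 (linear, from γ-deprotonation) | C1=CC(C)=C(O[Li])[C@@](C)(CC=C)[C@@H]1C(C)=C | intermediate
7 | trimethylsilyl dienol ether of 5 (1-silyloxy-1,3-diene) | C1=CC(C)=C(O[Si](C)(C)C)[C@@](C)(CC=C)[C@@H]1C(C)=C | intermediate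
8 | (4S,5S,6S)-6-allyl-4-hydroxy-2,6-dimethyl-5-(prop-1-en-2-yl)cyclohex-2-en-1-one (OH trans to isopropenyl) | O[C@H]1C=C(C)C(=O)[C@@](C)(CC=C)[C@@H]1C(C)=C | intermediate
9 | (1S,5S,6S)-5-allyl-3,5-dimethyl-4-oxo-6-(prop-1-en-2-yl)cyclohex-2-en-1-yl acetate | CC(=O)O[C@H]1C=C(C)C(=O)[C@@](C)(CC=C)[C@@H]1C(C)=C | intermediate
10 | (1S,5S,6S)-3,5-dimethyl-4-oxo-5-(3-oxopropyl)-6-(prop-1-en-2-yl)cyclohex-2-en-1-yl acetate | CC(=O)O[C@H]1C=C(C)C(=O)[C@@](C)(CCC=O)[C@@H]1C(C)=C | intermediate
11 | 6α-acetoxy-3-hydroxy-11-nordrim-7-en-9-one (trans-decalin, 5α-H, 10β-CH3, C3 epimers) | CC(=O)O[C@H]1C=C(C)C(=O)[C@@]2(C)CCC(O)C(C)(C)[C@H]12 | intermediate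
12 | 6α-acetoxydrima-7,9(11)-dien-3-ol (C3 epimers) | CC(=O)O[C@H]1C=C(C)C(=C)[C@@]2(C)CCC(O)C(C)(C)[C@H]12 | intermediate
13 | bis(9-BBN) adduct of 12 (C11–B alkylborane and C3–O–B borinate, 9α-H) | CC(=O)O[C@H]1C=C(C)[C@H](CB3C4CCCC3CCC4)[C@@]2(C)CCC(OB3C4CCCC3CCC4)C(C)(C)[C@H]12 | intermediate
14 | 6α-acetoxydrim-7-ene-3,11-diol (9α-H, C3 epimers) | CC(=O)O[C@H]1C=C(C)[C@H](CO)[C@@]2(C)CCC(O)C(C)(C)[C@H]12 | intermediate
15 | umbelliferone, 7-hydroxy-2H-chromen-2-one | Oc1ccc2ccc(=O)oc2c1 | starting material
16 | 7-[(6α-acetoxy-3-hydroxydrim-7-en-11-yl)oxy]-2H-chromen-2-one (C3 epimers) | CC(=O)O[C@H]1C=C(C)[C@H](COc2ccc3ccc(=O)oc3c2)[C@@]2(C)CCC(O)C(C)(C)[C@H]12 | intermediate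
17 | 7-[(6α-acetoxy-3-oxodrim-7-en-11-yl)oxy]-2H-chromen-2-one, CNP0140705.1 | CC(=O)O[C@H]1C=C(C)[C@H](COc2ccc3ccc(=O)oc3c2)[C@@]2(C)CCC(=O)C(C)(C)[C@H]12 | target

**Totals**
Total step count: 10. Longest linear sequence: 10 steps, from 1 to 17 (15 is used as purchased).

**Steps most likely to fail**

1. Step 6. The tertiary radical may be reduced before it cyclises (net hydrogenation of the isopropenyl group), the addition to the aldehyde may revert by β-scission of the alkoxy radical, or the silane may reduce the aldehyde. The fallback sets out from aldehyde 10. Hydroxylamine-O-sulfonic acid in aqueous THF should convert the aldehyde in one pot into the nitrile F1. The same iron hydride conditions then effect the known HAT-initiated alkene–nitrile cyclisation, in which addition gives an iminyl radical and is not reversible, and acidic work-up hydrolyses the ketimine to the 3,9-diketone F2. NaBH4 in MeOH/CH2Cl2 at −78 °C should reduce the saturated C3 ketone in preference to the conjugated C9 ketone flanked by quaternary C10 and the C8 methyl, which returns the route to 11.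

2. Step 7. The C9 carbonyl, flanked by quaternary C10 and the C8 methyl, may resist addition of the titanium methylene reagent, and Lewis-acid ionisation of the dienyl acetate product may lead to elimination. The fallback sets out from 11 and replaces the one-step methylenation by a Peterson olefination. (Trimethylsilyl)methyllithium with CeCl3 in THF at −78 °C is an oxophilic, weakly basic reagent that adds to hindered ketones much faster than to esters, and it should give the β-hydroxysilane F3, one equivalent being consumed by the free alcohol. Brief treatment with buffered aqueous HF in MeCN should then eliminate silanol and give the diene 12, where the route resumes.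

3. Step 3. The peracid may attack the proximal enol-ether bond (α- instead of γ-hydroxylation), may epoxidise the isopropenyl group, or may show poor facial selectivity. The fallback sets out from 5 through the same silyl dienol ether 7. Tetraphenylporphyrin-sensitised photo-oxygenation (O2, visible light, CH2Cl2, −78 °C) lets singlet oxygen add in a [4+2] manner across the diene termini C6 and C9, so that oxygen can only arrive at C6, from the same less hindered face. Collapse of the silyl peroxyketal on methanol work-up should give the γ-hydroperoxy enone F4, which PPh3 reduces to the γ-hydroxy enone 8.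

**Further compounds**
F1 | step 6 | (1S,5S,6S)-5-(2-cyanoethyl)-3,5-dimethyl-4-oxo-6-(prop-1-en-2-yl)cyclohex-2-en-1-yl acetate | CC(=O)O[C@H]1C=C(C)C(=O)[C@@](C)(CCC#N)[C@@H]1C(C)=C
F2 | step 6 | 6α-acetoxy-11-nordrim-7-ene-3,9-dione | CC(=O)O[C@H]1C=C(C)C(=O)[C@@]2(C)CCC(=O)C(C)(C)[C@H]12
F3 | step 7 | 6α-acetoxy-9-[(trimethylsilyl)methyl]-11-nordrim-7-ene-3,9-diol (C3 and C9 epimers) | CC(=O)O[C@H]1C=C(C)C(O)(C[Si](C)(C)C)[C@@]2(C)CCC(O)C(C)(C)[C@H]12
F4 | step 3 | (4S,5S,6S)-6-allyl-4-hydroperoxy-2,6-dimethyl-5-(prop-1-en-2-yl)cyclohex-2-en-1-one | OO[C@H]1C=C(C)C(=O)[C@@](C)(CC=C)[C@@H]1C(C)=C
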